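The C2-symmetric target is cut at C3–C3'' into two identical (2S)-flavanones, joined at the end by oxidative coupling of their enol silanes, in which each C2 aryl group directs the new C3 centre. Each chromanone C ring (O1, C2, C3, C4, C4a, C8a) is made from the five-membered furan ring of a flat 2-aryl-3-silyloxybenzofuran: enantioselective methylene transfer to C2=C3 dearomatises it, and base-induced opening of the cyclopropanol inserts the CH2 as C3. The step exploits the 1,3-relation of the C4 carbonyl and the benzylic, O1-bearing C2, which directs cleavage of the internal cyclopropane bond and fixes C2.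

Key step: step 4

Assumption: the sense of induction of the dipeptide–zinc carbenoid on this tetrasubstituted enol ether cannot be predicted with confidence, so the ligand antipode that gives (1aR,6bR)-7 is to be used; the base-induced cyclopropanol opening is taken to invert the protonated carbon, as is usual in protic base (if retention were found, the other ligand antipode would be used).

Step 1
Reactants: 1 4,6-dihydroxybenzofuran-3(2H)-one
Product: 2 6-(benzyloxy)-4-hydroxybenzofuran-3(2H)-one
Conditions: BnBr (1.05 equiv), K2CO3, DMF, 0 °C to rt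
Reagents that add atoms: benzyl bromide BrCc1ccccc1
Why: Williamson ether synthesis, in which the 6-OH (para to the carbonyl, not chelated) is the more acidic phenol and should be alkylated selectively while the hydrogen-bonded 4-OH stays free.

Step 2
Reactants: 2 6-(benzyloxy)-4-hydroxybenzofuran-3(2H)-one
Product: 3 6-(benzyloxy)-4-methoxybenzofuran-3(2H)-one
Conditions: Me2SO4, K2CO3, acetone, reflux
Reagents that add atoms: dimethyl sulfate COS(=O)(=O)OC
Why: Williamson O-methylation of the remaining chelated phenol under the forcing conditions used for peri-hydroxy ketones; the benzyl ether and the ketone are not affected.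

Step 3
Reactants: 3 6-(benzyloxy)-4-methoxybenzofuran-3(2H)-one; 4 4-bromoanisole
Product: 6 6-(benzyloxy)-4-methoxy-2-(4-methoxyphenyl)-3-(trimethylsilyloxy)benzofuran, via 2-arylbenzofuranone 5 (not isolated)
Conditions: Pd2(dba)3 (2 mol %), XPhos, NaOt-Bu (2.2 equiv), toluene, 80 °C; then TMSCl, 0 °C
Reagents that add atoms: chlorotrimethylsilane C[Si](C)(C)Cl
Why: Pd-catalysed ketone α-arylation (Buchwald–Hartwig type) should stop at monoarylation because 5 is held as its aromatic 3-oxidobenzofuran enolate, which is O-silylated in the same flask so that the air-sensitive 2-aryl-3-hydroxybenzofuran is never handled.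

Step 4
Reactants: 6 6-(benzyloxy)-4-methoxy-2-(4-methoxyphenyl)-3-(trimethylsilyloxy)benzofuran
Product: 9 (2S)-7-(benzyloxy)-5-methoxy-2-(4-methoxyphenyl)chroman-4-one, via silyloxycyclopropane 7 (not isolated), via cyclopropanol 8 (not isolated)
Conditions: Et2Zn, CH2I2, Boc-Val-Pro-OMe dipeptide ligand (25 mol %), CH2Cl2, −40 to 0 °C; then K2CO3, MeOH, 0 °C; AcOH quench
Reagents that add atoms: diiodomethane ICI
Why: The dipeptide-ligated zinc carbenoid adds CH2 suprafacially to the electron-rich C2=C3 enol-ether bond of the flat benzofuran ([2+1] closure of the cyclopropane, the asymmetric Simmons–Smith cyclopropanation of silyl enol ethers), which dearomatises the furan ring and sets C1a and C6b of 7 under ligand control alone. Methanolysis of the silyl ether gives cyclopropanol 8, whose alkoxide cleaves the internal C1a–C6b bond while C1a is protonated (base-induced cyclopropanol opening, a homoenolate-type homoketonisation), so the five-membered ring O–C1a–C6b–C6a–C2a becomes the six-membered chromanone with the transferred CH2 as C3. This opening is stereospecific, with inversion at the protonated carbon, so (1aR,6bR)-8 should give (2S)-9. The selectivity needed is cleavage of the internal bond and not of C1–C6b; the aryl group and O1 on C1a stabilise the developing carbanion, and only this cleavage releases the strain of the fused bicycle. Short exposure to K2CO3/MeOH at 0 °C and the acetic acid quench should keep reversible oxa-Michael opening of 9 from eroding C2.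

Step 5
Reactants: 9 (2S)-7-(benzyloxy)-5-methoxy-2-(4-methoxyphenyl)chroman-4-one
Product: 10 (2S)-7-(benzyloxy)-5-methoxy-2-(4-methoxyphenyl)-4-(trimethylsilyloxy)-2H-chromene
Conditions: TMSOTf, Et3N, CH2Cl2, 0 °C
Reagents that add atoms: trimethylsilyl triflate C[Si](C)(C)OS(=O)(=O)C(F)(F)F
Why: Soft enolisation to the silyl enol ether avoids a free flavanone enolate, which would open by E1cB loss of the O1 phenoxide, and does not touch C2.

Step 6
Reactants: 10 (2S)-7-(benzyloxy)-5-methoxy-2-(4-methoxyphenyl)-4-(trimethylsilyloxy)-2H-chromene (two molecules)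
Product: 11 (2S,3R,2''S,3''R)-7,7''-bis(benzyloxy)-5,5''-dimethoxy-2,2''-bis(4-methoxyphenyl)-3,3''-bichromane-4,4''-dione
Conditions: Ag2O, DMSO, 65 °C
Reagents that add atoms: none
Why: Silver(I) oxide-mediated oxidative homocoupling of silyl enol ethers to a 1,4-diketone, in which each C3 centre should bond on the face anti to its C2 aryl group, so two (2S) halves give the 2,3-trans, 2'',3''-trans (3R,3''R) dimer, and any 3-epimer can be equilibrated to this all-equatorial isomer by enolisation without touching C2.

Step 7
Reactants: 11 (2S,3R,2''S,3''R)-7,7''-bis(benzyloxy)-5,5''-dimethoxy-2,2''-bis(4-methoxyphenyl)-3,3''-bichromane-4,4''-dione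
Product: 12 4',4''',5,5''-tetramethylchamaejasmin
Conditions: H2 (1 atm), 10% Pd/C, EtOAc, rt
Reagents that add atoms: none
Why: Hydrogenolysis of the two benzyl aryl ethers under neutral conditions should leave the aryl ketones, the methyl ethers, the cyclic benzylic C2–O1 ethers and the epimerisable C3/C3'' centres unchanged.

Compound list
1 | 4,6-dihydroxybenzofuran-3(2H)-one | O=C1COc2cc(O)cc(O)c12 | starting material
2 | 6-(benzyloxy)-4-hydroxybenzofuran-3(2H)-one | O=C1COc2cc(OCc3ccccc3)cc(O)c12 | intermediate
3 | 6-(benzyloxy)-4-methoxybenzofuran-3(2H)-one | O=C1COc2cc(OCc3ccccc3)cc(OC)c12 | intermediate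
4 | 4-bromoanisole | COc1ccc(Br)cc1 | starting material
5 | 6-(benzyloxy)-4-methoxy-2-(4-methoxyphenyl)benzofuran-3(2H)-one (racemic, present as its sodium enolate) | COc1ccc(cc1)C1Oc2cc(OCc3ccccc3)cc(OC)c2C1=O | intermediate
6 | 6-(benzyloxy)-4-methoxy-2-(4-methoxyphenyl)-3-(trimethylsilyloxy)benzofuran | COc1ccc(cc1)-c1oc2cc(OCc3ccccc3)cc(OC)c2c1O[Si](C)(C)C | intermediate
7 | (1aR,6bR)-4-(benzyloxy)-6-methoxy-1a-(4-methoxyphenyl)-6b-(trimethylsilyloxy)-1a,6b-dihydro-1H-cyclopropa[b]benzofuran | COc1ccc(cc1)[C@]12C[C@@]1(O[Si](C)(C)C)c1c(OC)cc(OCc3ccccc3)cc1O2 | intermediate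
8 | (1aR,6bR)-4-(benzyloxy)-6-methoxy-1a-(4-methoxyphenyl)-1a,6b-dihydro-1H-cyclopropa[b]benzofuran-6b-ol | COc1ccc(cc1)[C@]12C[C@@]1(O)c1c(OC)cc(OCc3ccccc3)cc1O2 | intermediate
9 | (2S)-7-(benzyloxy)-5-methoxy-2-(4-methoxyphenyl)chroman-4-one | COc1ccc([C@H]2Oc3cc(OCc4ccccc4)cc(OC)c3C(=O)C2)cc1 | intermediate
10 | (2S)-7-(benzyloxy)-5-methoxy-2-(4-methoxyphenyl)-4-(trimethylsilyloxy)-2H-chromene | COc1ccc([C@H]2Oc3cc(OCc4ccccc4)cc(OC)c3C(O[Si](C)(C)C)=C2)cc1 | intermediate
11 | (2S,3R,2''S,3''R)-7,7''-bis(benzyloxy)-5,5''-dimethoxy-2,2''-bis(4-methoxyphenyl)-3,3''-bichromane-4,4''-dione | COc1ccc([C@H]2Oc3cc(OCc4ccccc4)cc(OC)c3C(=O)[C@@H]2[C@H]2C(=O)c3c(OC)cc(OCc4ccccc4)cc3O[C@@H]2c2ccc(OC)cc2)cc1 | intermediate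
12 | 4',4''',5,5''-tetramethylchamaejasmin, (2S,3R,2''S,3''R)-7,7''-dihydroxy-5,5''-dimethoxy-2,2''-bis(4-methoxyphenyl)-3,3''-bichromane-4,4''-dione | COc1ccc([C@H]2Oc3cc(O)cc(OC)c3C(=O)[C@@H]2[C@H]2C(=O)c3c(OC)cc(O)cc3O[C@@H]2c2ccc(OC)cc2)cc1 | target

Total step count: 7. Longest linear sequence: 7 steps (1 to 12).

Steps most likely to fail

Step 4. The carbenoid may discriminate poorly between the two faces of a hindered, tetrasubstituted aromatic enol ether, or transfer methylene too slowly so that desilylation competes. Configuration at C2 may also erode during the basic opening, through planarisation of the benzylic carbanion or reversible oxa-Michael opening of 9. Fallback: starting from 6, ligand-free Simmons–Smith cyclopropanation gives the racemic silyloxycyclopropane F1, methanolysis gives the racemic cyclopropanol F2, and this opens to the racemic flavanone F3. Kinetic resolution by Ru(II)/TsDPEN asymmetric transfer hydrogenation (HCO2H/Et3N), a known way to resolve flavanones, then reduces the (2R) enantiomer to the cis-flavan-4-ol F4 and leaves (2S)-flavanone, so the route is rejoined at 9.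

Step 6. The C3 radical may fragment by loss of the O1 aryloxy group (ring opening to a chalcone), be dehydrogenated to the flavone, or be protodesilylated back to 9; the two halves may also combine with low facial selectivity. Fallback: starting from 9, soft enolisation with i-Pr2Si(OTf)2 (0.5 equiv) and Et3N gives the silylene-bridged bis(enol ether) F5. Oxidation with CAN/NaHCO3 in MeCN at −20 °C then couples the two enol ethers within one molecule (silicon-tethered oxidative enolate coupling), and the route is rejoined at 11.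

Step 3. Reductive elimination from the stabilised, aromatic enolate may be slow, so that O-arylation, double arylation or base-induced self-condensation of 3 take over. Fallback: starting from 3, TMSOTf/Et3N gives the 3-silyloxybenzofuran F6, and copper-catalysed arylation of this enol silane with (4-methoxyphenyl)(mesityl)iodonium triflate gives the 2-arylbenzofuranone, so the route is rejoined at 5, which is silylated as in step 3.

Further compounds
F1 | step 4 | rac-4-(benzyloxy)-6-methoxy-1a-(4-methoxyphenyl)-6b-(trimethylsilyloxy)-1a,6b-dihydro-1H-cyclopropa[b]benzofuran (racemic, cis-fused) | COc1ccc(cc1)C12CC1(O[Si](C)(C)C)c1c(OC)cc(OCc3ccccc3)cc1O2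
F2 | step 4 | rac-4-(benzyloxy)-6-methoxy-1a-(4-methoxyphenyl)-1a,6b-dihydro-1H-cyclopropa[b]benzofuran-6b-ol (racemic, cis-fused) | COc1ccc(cc1)C12CC1(O)c1c(OC)cc(OCc3ccccc3)cc1O2
F3 | step 4 | rac-7-(benzyloxy)-5-methoxy-2-(4-methoxyphenyl)chroman-4-one | COc1ccc(C2Oc3cc(OCc4ccccc4)cc(OC)c3C(=O)C2)cc1
F4 | step 4 | (2R,4R)-7-(benzyloxy)-5-methoxy-2-(4-methoxyphenyl)chroman-4-ol | COc1ccc([C@@H]2Oc3cc(OCc4ccccc4)cc(OC)c3[C@H](O)C2)cc1
F5 | step 6 | bis[(2S)-7-(benzyloxy)-5-methoxy-2-(4-methoxyphenyl)-2H-chromen-4-yloxy]diisopropylsilane | CC(C)[Si](OC1=C[C@@H](c2ccc(OC)cc2)Oc2cc(OCc3ccccc3)cc(OC)c12)(OC1=C[C@@H](c2ccc(OC)cc2)Oc2cc(OCc3ccccc3)cc(OC)c12)C(C)C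
F6 | step 3 | 6-(benzyloxy)-4-methoxy-3-(trimethylsilyloxy)benzofuran | COc1cc(OCc2ccccc2)cc2occ(O[Si](C)(C)C)c12
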